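**Remark on numbering.** Ring atoms keep the target's numbers throughout: C4(Me)–C5 epoxide, C6 ester carbon, C7 isopropyl carbon, C8=C9 alkene, C10 carbinol, C1–C3 methylenes. In the cyclohexane intermediates the ring is C4–C3–C2–C1–C10–C9.

## Analysis of the target

The target 29 is a ten-membered carbocycle of the germacrane type with five stereocentres: C4 (quaternary epoxide carbon with methyl), C5, C6 (4-hydroxybenzoate), C7 (isopropyl) and C10 (tertiary carbinol with methyl). In this numbering they are 4S, 5R, 6R, 7S, 10R, and C8=C9 is E. C4 to C7 are contiguous: the oxirane is cis with respect to the ring (C3 and C6 on the same side), and the C6 oxygen is anti (erythro) to the epoxide oxygen. C10 is remote from this array and is separated from C7 by the E alkene. The trisubstituted epoxide faces a transannular alkene, C10 is a tertiary allylic alcohol, and the ester carries a free phenol, so acid and strong base have to be kept away from the late intermediates. The difficulty is the medium ring combined with the C4–C7 stereotetrad and the remote C10. Without the epoxide oxygen, C4=C5 and C8=C9 form a cyclodeca-1,5-diene whose C6–C7 bond is a Cope retron. With oxygen on C4 this diene is the enolate product of an oxy-Cope rearrangement of a 1,2-dialkenylcyclohexanol whose ring bond is C4–C9; the route rests on this feature.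

## Retrosynthetic reasoning

**Silyl ethers and the ester (29 ⇒ 28 ⇒ 24 + 27).** The O–Si bonds and the acyl C6–O bond are cut first. The aryl ester and free phenol are the most base-sensitive parts, so they come last. The forward steps must acylate a hindered secondary alcohol next to an epoxide and then remove two silyl groups without acid.

**Epoxide (24 ⇒ 23 ⇒ 22).** The two C–O bonds of the oxirane are cut to give the Z-trisubstituted allylic alcohol 23, which comes from its 4-methoxybenzyl ether 22. The C6 carbinol is the only handle that can direct oxygen to C4=C5 and leave C8=C9 alone. The forward reaction must place the oxygen anti to the C6 oxygen.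

**C4–CH3 (22 ⇒ 21).** The methyl group is cut because the rearrangement delivers C4 as an enolate oxygen. The enol triflate 21 preserves both the position and the geometry of that enolate, and a stereoretentive sp2–sp3 coupling finishes the alkene.

**Key disconnection (21 ⇒ 18).** C6–C7 is cut and C4–C9 is reconnected. This turns the ten-membered ring into the cyclohexanol 18, which carries an (E)-2-alkoxyvinyl group on the C4 carbinol and an (E)-3-methylbut-1-enyl group on C9, cis to each other. What is gained is a ring made by expansion instead of end-to-end closure, and C6 and C7 set together from two E alkenes. The C10 oxygen is carried as a triethylsilyl ether so that the enolate is the only anion present when the triflating agent is added.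

**Enol ether C6–O (18 ⇒ 16 + 17, 16 ⇒ 15).** The (E)-alkoxyvinyl carbinol is acid-labile and is therefore made late. It comes from the terminal alkyne 15 by syn hydroboration to 16 and a copper-mediated C–O coupling with 17. Both steps retain geometry, so the E configuration is secure.

**C9–C8 (15 ⇐ 14 ⇐ 13 ⇒ 8 + 11).** The alkenyl group is cut from C9, which leads back to the epoxide 8. SN2 opening at C9 puts the alkenyl group anti to the C10 oxygen and, because C4 is already quaternary, cis to the C4 carbon substituent. The opposite order is avoided. Opening first and then adding a nucleophile to a C4 ketone would require attack syn to the C9 alkenyl group and past an axial C10 methyl. The other face would be preferred, and the resulting trans-dialkenyl isomer would give the ring-trans enolate. No equilibration at C9 is needed or wanted. The C4 oxygen is masked as a trimethylsilyl ether and the C10 oxygen as a triethylsilyl ether, so that the two tertiary hydroxyls are told apart.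

**C4–C5 (8 ⇒ 4 + 5).** The alkynyl group is cut from C4. The acetylide must add to the epoxy ketone 4 anti to the epoxide oxygen, which makes the C4 oxygen cis to the future C10 oxygen.

**Epoxy ketone (4 ⇒ 3 ⇒ 2 ⇒ 1).** Enantioselective reduction of 1, hydroxyl-directed epoxidation and reoxidation give 4. The catalyst fixes the absolute configuration and the hydroxyl fixes the epoxide face. The side fragments 11 and 27 come from 9 and 25.

## Alternatives that were turned down

**Alternative 1:** The ring is cut at C5–C6. The open-chain (Z)-iodoalkene aldehyde A1 would be closed with CrCl2 and catalytic NiCl2 at high dilution to the macrocyclic dienol A2. In its favour, the coupling is mild and chemoselective, the Z alkene is preset, and A2 is the same compound as 23, so the endgame would be shared. Against it, C6 is created during a ten-membered closure with only C7 to induce it, and Felkin-type control is unreliable there. A1 is an α-branched β,γ-unsaturated aldehyde whose C7 hydrogen is both α to the carbonyl and allylic, so epimerisation and conjugation threaten. C7 and C10 would have to be set independently in an acyclic chain. On mildness and on avoiding a β-alkoxy enolate this alternative is stronger. The chosen route instead sets C6 and C7 in one stereospecific event and forms the ring without dilution.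

**Alternative 2:** The ring is cut at C1–C2. The epoxy sulfone A3 would be deprotonated next to sulfur with LiN(iPr)2, and the carbanion would open the epoxide methylene to give A4. In its favour, the bond forms far from the stereocentres, the opening is irreversible, and both alkenes are preformed, so no alkene geometry depends on a transition state; on that point it is at least as strong. Against it, an untemplated SN2 closure of a ten-membered ring is slow. The epoxide of A3 is a vinyl oxirane, open to SN2' attack and base-induced isomerisation. A4 forms as a C2 epimer mixture, and the sulfone must then be removed reductively next to two allylic C–O bonds. That adds at least two steps after the ring closure, and C6, C7 and C10 all need acyclic stereocontrol. The chosen route carries no auxiliary group and builds two stereocentres in the ring-forming step.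

**Alternative 3:** The ring is cut at C3–C4. 9-BBN would hydroborate the terminal alkene of A5, and PdCl2(dppf) with Cs2CO3 would couple the alkylborane with the iodoalkene to give A6. In its favour, the sp3–sp2 coupling is robust, the trisubstituted alkene geometry is fixed by the iodide, no stereocentre is made in the closure, and no strongly basic step is involved. On functional-group tolerance it is stronger than the chosen route. Against it, all four stereocentres and a (Z)-2-iodoalkene next to C6 must be built into A5. The closure passes through a strained palladacycle that competes with β-hydride elimination and oligomerisation. The chosen route offers ring formation by expansion and substrate-controlled creation of C6 and C7 from two simple alkenes, which is a shorter path to the stereochemical array.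

Key step: step 11

**Remark on the chemistry.** It is assumed that the (R)-configured CBS catalyst delivers hydride so as to give the (S)-allylic alcohol, with the alkenyl carbon acting as the larger ketone substituent.

## Route

Step 1
Reactants: 1 3-methylcyclohex-2-en-1-one
Product: 2 (S)-3-methylcyclohex-2-en-1-ol
Conditions: (R)-2-methyl-CBS-oxazaborolidine (10 mol %), catecholborane, toluene, −78 °C
Reagents that add atoms: none
Why: Corey–Bakshi–Shibata reduction of an enone; the catalyst binds the ketone with the alkenyl carbon as the large group and delivers hydride to one face, which sets C4 and with it the absolute configuration of the whole route.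

Step 2
Reactants: 2 (S)-3-methylcyclohex-2-en-1-ol
Product: 3 (1S,2S,3R)-2,3-epoxy-3-methylcyclohexan-1-ol
Conditions: VO(acac)2 (2 mol %), t-BuOOH, CH2Cl2, 0 °C → rt
Reagents that add atoms: tert-butyl hydroperoxide CC(C)(C)OO
Why: Hydroxyl-directed vanadium-catalysed epoxidation of a cyclic allylic alcohol; the peroxide is delivered from the vanadium alkoxide to the face of the hydroxyl, so the epoxide oxygen at C9 and C10 is cis to the C4 oxygen.

Step 3
Reactants: 3 (1S,2S,3R)-2,3-epoxy-3-methylcyclohexan-1-ol
Product: 4 (2R,3R)-2,3-epoxy-3-methylcyclohexan-1-one
Conditions: Dess–Martin periodinane, NaHCO3, CH2Cl2, 0 °C → rt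
Reagents that add atoms: none
Why: Buffered Dess–Martin oxidation of a secondary alcohol; the conditions are neutral, so the α,β-epoxy ketone is not opened and C9 and C10 are untouched.

Step 4
Reactants: 4 (2R,3R)-2,3-epoxy-3-methylcyclohexan-1-one; 5 ethynyltrimethylsilane
Product: 8 2,3-epoxy-3-methyl-1-[(trimethylsilyl)ethynyl]-1-(trimethylsilyloxy)cyclohexane (silyloxy group cis to the epoxide oxygen), via lithium (trimethylsilyl)acetylide 6 (not isolated), via lithium alkoxide 7 (not isolated)
Conditions: 5, n-BuLi, THF, −78 °C; 4, −78 °C; Me3SiCl, −78 → 0 °C
Reagents that add atoms: chlorotrimethylsilane C[Si](C)(C)Cl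
Why: 1,2-Addition of a lithium acetylide to an α,β-epoxy ketone; the nucleophile enters anti to the epoxide C–O bond (Felkin-type and steric control), so the C4 oxygen ends cis to the epoxide oxygen and the alkynyl group on the opposite face. Silylation of the alkoxide in the same flask masks the C4 oxygen for the next steps.

Step 5
Reactants: 9 3-methylbut-1-yne
Product: 11 (E)-1-iodo-3-methylbut-1-ene, via (E)-diisobutyl(3-methylbut-1-enyl)alane 10 (not isolated)
Conditions: iBu2AlH, hexane, 50 °C (sealed tube); I2, THF, −78 → 0 °C
Reagents that add atoms: iodine II
Why: Syn hydroalumination of a terminal alkyne followed by iodinolysis of the C–Al bond with retention gives the E iodoalkene.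

Step 6
Reactants: 8 epoxy bis-silyl compound; 11 (E)-1-iodo-3-methylbut-1-ene
Product: 13 1-methyl-2-[(E)-3-methylbut-1-enyl]-3-[(trimethylsilyl)ethynyl]-3-(trimethylsilyloxy)cyclohexan-1-ol (two oxygens cis; alkenyl group trans to both), via (E)-3-methylbut-1-enyllithium 12 (not isolated)
Conditions: 11, t-BuLi (2 equiv), Et2O, −78 °C; 8, BF3·OEt2, THF, −78 → −40 °C
Reagents that add atoms: none
Why: BF3-promoted SN2 opening of an epoxide by an alkenyllithium; attack at the secondary carbon C9 anti to the C–O bond (trans-diaxial mode) inverts C9, so the alkenyl group is trans to the C10 oxygen and cis to the C4 alkynyl group. The C10 oxygen and methyl keep their configuration, and the tertiary carbon C10 is not a site for SN2 attack.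

Step 7
Reactants: 13 tertiary alcohol
Product: 14 triethylsilyl ether of 13 at the C10 oxygen
Conditions: Et3SiOTf, 2,6-lutidine, CH2Cl2, −78 → 0 °C
Reagents that add atoms: triethylsilyl trifluoromethanesulfonate CC[Si](CC)(CC)OS(=O)(=O)C(F)(F)F
Why: Silyl triflate silylation of a hindered tertiary alcohol; the C10 hydroxyl is the only free hydroxyl, so the more robust silyl group is placed there unambiguously.

Step 8
Reactants: 14 bis-silyl ether with silylalkyne
Product: 15 1-ethynyl-3-methyl-2-[(E)-3-methylbut-1-enyl]-3-(triethylsilyloxy)cyclohexan-1-ol (oxygens cis; alkenyl group trans to both)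
Conditions: K2CO3, MeOH, rt
Reagents that add atoms: none
Why: Methanolysis removes the alkynyl trimethylsilyl group and the tertiary trimethylsilyl ether, while the more hindered triethylsilyl ether survives; this frees the C4 hydroxyl and the terminal alkyne in one operation.

Step 9
Reactants: 15 ethynyl carbinol
Product: 16 (E)-alkenyl pinacol boronate (boron on C6, C5=C6 E, C4 hydroxyl free)
Conditions: pinacolborane (3 equiv), Cp2Zr(H)Cl (10 mol %), Et3N (10 mol %), CH2Cl2, rt → 40 °C; aqueous work-up
Reagents that add atoms: pinacolborane CC1(C)OBOC1(C)C
Why: Zirconocene-catalysed syn hydroboration of a terminal alkyne places boron on the terminal carbon and gives the E alkenyl boronate; the hindered internal alkene does not react, and the borate formed at the free hydroxyl is hydrolysed on work-up.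

Step 10
Reactants: 16 (E)-alkenyl pinacol boronate; 17 4-methoxybenzyl alcohol
Product: 18 1-[(E)-2-(4-methoxybenzyloxy)vinyl]-3-methyl-2-[(E)-3-methylbut-1-enyl]-3-(triethylsilyloxy)cyclohexan-1-ol (alkenyl groups cis; C4 hydroxyl cis to the C10 silyloxy group)
Conditions: 17 (5 equiv), Cu(OAc)2 (20 mol %), Et3N, 4 Å MS, O2 (1 atm), CH2Cl2, rt; chromatography on Et3N-deactivated silica
Reagents that add atoms: none
Why: Chan–Lam-type copper-mediated coupling of an alkenyl boronate with an aliphatic alcohol forms the enol ether with retention of the E geometry; the tertiary hydroxyl cannot reach the trans-disposed boron-bearing carbon and is too hindered to compete intermolecularly.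

Step 11
Reactants: 18 cis-dialkenyl cyclohexanol
Product: 21 ten-membered dienyl triflate (C4 OTf, C4=C5 with C3 and C6 cis, C6 4-methoxybenzyl ether, C8=C9 E, C10 OSiEt3), via potassium alkoxide 19 (not isolated), via potassium enolate 20 (not isolated)
Conditions: KH, 18-crown-6, THF, −20 → 0 °C; PhNTf2, −78 → −30 °C
Reagents that add atoms: N-phenylbis(trifluoromethanesulfonimide) O=S(=O)(N(c1ccccc1)S(=O)(=O)C(F)(F)F)C(F)(F)F
Why: KH with 18-crown-6 turns the C4 hydroxyl into the dissociated potassium alkoxide 19, which weakens C4–C9 so that the [3,3] shift through C6–C5–C4–C9–C8–C7 runs near 0 °C; this is the anionic oxy-Cope ring expansion known for 1,2-dialkenylcyclohexanols, followed by the usual O-sulfonylation of a potassium enolate. The ten-membered ring is not closed end to end but arises by ring expansion, C6–C7 forming as the cyclohexane bond C4–C9 breaks. The cis-dialkenyl cyclohexane reacts from the chair with the C4 oxygen and the C10 silyloxy group axial, the C4 vinyl group equatorial and the C9 alkenyl group axial (the other chair has the C4 vinyl and C10 methyl 1,3-diaxial), and this maps onto a chair transition state with the C4 oxygen and C10 pseudo-equatorial and C3 pseudo-axial. In that chair both E alkenes carry their substituents (the ether oxygen on C6, isopropyl on C7) pseudo-equatorially, so C6 and C7 are set together, and their absolute sense is fixed by the C4 and C9 configurations; C10 is untouched. The pseudo-equatorial C10 gives the E C8=C9 alkene and the pseudo-axial C3 gives the enolate with C3 and C6 cis, which PhNTf2 fixes as the triflate. The step needs chair over boat and capture of 20 before the C6 alkoxide is lost by E1cB; the first is secured by the cis alkenyl groups and the equatorial preference of the bulky C10, the second by keeping 20 cold and by the silyl group on C10, which leaves the enolate as the only reactive anion. Any triethylsilyl transfer between the two syn 1,3-oxygens is harmless, because only the C4 alkoxide can rearrange and the equilibrium drains through it.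

Step 12
Reactants: 21 dienyl triflate
Product: 22 methyl diene (C4 methyl, C4=C5 Z with C3 and C6 cis, C6 4-methoxybenzyl ether, C10 OSiEt3)
Conditions: MeMgBr, Fe(acac)3 (10 mol %), THF/NMP, −30 → 0 °C
Reagents that add atoms: methylmagnesium bromide C[Mg]Br
Why: Iron-catalysed cross-coupling of an alkenyl triflate with a methyl Grignard reagent proceeds with retention of alkene geometry; the ether and silyl ether are inert, and the C6 oxygen is γ to the metal-bearing carbon, so it cannot be lost by β-elimination.

Step 13
Reactants: 22 methyl diene
Product: 23 allylic alcohol (C6 hydroxyl free, C10 OSiEt3)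
Conditions: DDQ, CH2Cl2/pH 7 buffer, 0 °C
Reagents that add atoms: none
Why: Oxidative cleavage of a 4-methoxybenzyl ether through its benzylic cation and hemiacetal; buffered, cold conditions leave the silyl ether intact and limit over-oxidation of the allylic alcohol.

Step 14
Reactants: 23 allylic alcohol
Product: 24 epoxy alcohol (4S,5R epoxide, oxygen anti to the C6 hydroxyl, C10 OSiEt3)
Conditions: Ti(OiPr)4 (1 equiv), D-(−)-diisopropyl tartrate (1.2 equiv), t-BuOOH, 4 Å MS, CH2Cl2, −20 °C
Reagents that add atoms: tert-butyl hydroperoxide CC(C)(C)OO
Why: Sharpless epoxidation of a secondary allylic alcohol in its matched pairing; D-(−)-tartrate delivers oxygen to the face that is fast for this C6 configuration and gives the erythro (anti) epoxy alcohol, which sets C4 and C5. The isolated C8=C9 alkene has no free allylic hydroxyl, since C10 is silylated, and is not touched.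

Step 15
Reactants: 25 4-hydroxybenzoic acid
Product: 27 4-(tert-butyldimethylsilyloxy)benzoic acid, via silyl ester 26 (not isolated)
Conditions: t-BuMe2SiCl (2.4 equiv), imidazole, DMF, rt; K2CO3, MeOH/THF/H2O, rt; citric acid to pH 4
Reagents that add atoms: tert-butyldimethylsilyl chloride CC(C)(C)[Si](C)(C)Cl
Why: Bis-silylation followed by selective hydrolysis of the labile silyl ester leaves the aryl silyl ether and the free acid.

Step 16
Reactants: 24 epoxy alcohol; 27 4-(tert-butyldimethylsilyloxy)benzoic acid
Product: 28 bis-silylated ester (C6 4-silyloxybenzoate, C10 OSiEt3)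
Conditions: DCC, DMAP, CH2Cl2, 0 °C → rt
Reagents that add atoms: none
Why: Steglich esterification acylates the secondary C6 hydroxyl under neutral conditions, which the epoxide tolerates; C6 keeps its configuration because the C–O bond is not broken.

Step 17
Reactants: 28 bis-silylated ester
Product: 29 target (4S,5R,6R,7S,10R, 8E)
Conditions: Bu4NF, AcOH, THF, 0 °C → rt
Reagents that add atoms: none
Why: Buffered fluoride cleaves the aryl silyl ether quickly and the tertiary triethylsilyl ether more slowly; no acid is present, so the epoxide, the tertiary allylic alcohol and the ester survive.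

## Compound list

1 | 3-methylcyclohex-2-en-1-one | CC1=CC(=O)CCC1 | starting material
2 | (S)-3-methylcyclohex-2-en-1-ol | O[C@H]1CCCC(C)=C1 | intermediate
3 | (1S,2S,3R)-2,3-epoxy-3-methylcyclohexan-1-ol | O[C@H]1CCC[C@@]2(C)O[C@@H]12 | intermediate
4 | (2R,3R)-2,3-epoxy-3-methylcyclohexan-1-one | O=C1CCC[C@@]2(C)O[C@@H]12 | intermediate
5 | ethynyltrimethylsilane | C#C[Si](C)(C)C | starting material
6 | lithium (trimethylsilyl)acetylide | [Li]C#C[Si](C)(C)C | intermediate
7 | lithium alkoxide of the acetylide adduct of 4 (C4 oxygen cis to the epoxide oxygen) | [Li]O[C@@]1(C#C[Si](C)(C)C)CCC[C@@]2(C)O[C@@H]12 | intermediate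
8 | 2,3-epoxy-3-methyl-1-[(trimethylsilyl)ethynyl]-1-(trimethylsilyloxy)cyclohexane, silyloxy group cis to the epoxide oxygen | C[Si](C)(C)C#C[C@]1(O[Si](C)(C)C)CCC[C@@]2(C)O[C@@H]12 | intermediate
9 | 3-methylbut-1-yne | CC(C)C#C | starting material
10 | (E)-diisobutyl(3-methylbut-1-enyl)alane | CC(C)/C=C/[Al](CC(C)C)CC(C)C | intermediate
11 | (E)-1-iodo-3-methylbut-1-ene | CC(C)/C=C/I | intermediate
12 | (E)-3-methylbut-1-enyllithium | [Li]/C=C/C(C)C | intermediate
13 | 1-methyl-2-[(E)-3-methylbut-1-enyl]-3-[(trimethylsilyl)ethynyl]-3-(trimethylsilyloxy)cyclohexan-1-ol, oxygens cis, alkenyl trans to both | C[Si](C)(C)C#C[C@]1(O[Si](C)(C)C)CCC[C@@](C)(O)[C@@H]1/C=C/C(C)C | intermediate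
14 | triethylsilyl ether of 13 at the C10 oxygen | C[Si](C)(C)C#C[C@]1(O[Si](C)(C)C)CCC[C@@](C)(O[Si](CC)(CC)CC)[C@@H]1/C=C/C(C)C | intermediate
15 | 1-ethynyl-3-methyl-2-[(E)-3-methylbut-1-enyl]-3-(triethylsilyloxy)cyclohexan-1-ol, oxygens cis, alkenyl trans to both | C#C[C@]1(O)CCC[C@@](C)(O[Si](CC)(CC)CC)[C@@H]1/C=C/C(C)C | intermediate
16 | (E)-alkenyl pinacol boronate of 15 (boron on C6) | CC1(C)OB(/C=C/[C@]2(O)CCC[C@@](C)(O[Si](CC)(CC)CC)[C@@H]2/C=C/C(C)C)OC1(C)C | intermediate
17 | 4-methoxybenzyl alcohol | COc1ccc(CO)cc1 | starting material
18 | 1-[(E)-2-(4-methoxybenzyloxy)vinyl]-3-methyl-2-[(E)-3-methylbut-1-enyl]-3-(triethylsilyloxy)cyclohexan-1-ol, alkenyl groups cis, oxygens cis (precursor of the key step, C10 oxygen silylated) | O[C@@]1(/C=C/OCc2ccc(OC)cc2)CCC[C@@](C)(O[Si](CC)(CC)CC)[C@@H]1/C=C/C(C)C | intermediate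
19 | potassium alkoxide of 18 | [K+].[O-][C@@]1(/C=C/OCc2ccc(OC)cc2)CCC[C@@](C)(O[Si](CC)(CC)CC)[C@@H]1/C=C/C(C)C | intermediate
20 | potassium enolate of the ten-membered ketone (C4 enolate, C3 and C6 cis) | [K+].CC(C)[C@H]1/C=C/[C@](C)(O[Si](CC)(CC)CC)CCC/C([O-])=C\[C@@H]1OCc2ccc(OC)cc2 | intermediate
21 | ten-membered dienyl triflate, C6 4-methoxybenzyl ether, C10 triethylsilyl ether (product of the key step) | CC(C)[C@H]1/C=C/[C@](C)(O[Si](CC)(CC)CC)CCC/C(OS(=O)(=O)C(F)(F)F)=C\[C@@H]1OCc2ccc(OC)cc2 | intermediate
22 | methyl diene, C4=C5 Z, C6 4-methoxybenzyl ether, C10 triethylsilyl ether | CC(C)[C@H]1/C=C/[C@](C)(O[Si](CC)(CC)CC)CCC/C(C)=C\[C@@H]1OCc2ccc(OC)cc2 | intermediate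
23 | macrocyclic dienol, C6 hydroxyl free, C10 triethylsilyl ether | CC(C)[C@H]1/C=C/[C@](C)(O[Si](CC)(CC)CC)CCC/C(C)=C\[C@@H]1O | intermediate
24 | 4,5-epoxy alcohol, epoxide oxygen anti to the C6 hydroxyl, C10 triethylsilyl ether | CC(C)[C@H]1/C=C/[C@](C)(O[Si](CC)(CC)CC)CCC[C@]2(C)O[C@@H]2[C@@H]1O | intermediate
25 | 4-hydroxybenzoic acid | OC(=O)c1ccc(O)cc1 | starting material
26 | tert-butyldimethylsilyl 4-(tert-butyldimethylsilyloxy)benzoate | CC(C)(C)[Si](C)(C)OC(=O)c1ccc(O[Si](C)(C)C(C)(C)C)cc1 | intermediate
27 | 4-(tert-butyldimethylsilyloxy)benzoic acid | OC(=O)c1ccc(O[Si](C)(C)C(C)(C)C)cc1 | intermediate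
28 | bis-silylated ester (C6 4-(tert-butyldimethylsilyloxy)benzoate, C10 triethylsilyl ether) | CC(C)[C@H]1/C=C/[C@](C)(O[Si](CC)(CC)CC)CCC[C@]2(C)O[C@@H]2[C@@H]1OC(=O)c1ccc(O[Si](C)(C)C(C)(C)C)cc1 | intermediate
29 | target CNP0278889.1 | CC(C)[C@H]1/C=C/[C@](C)(O)CCC[C@]2(C)O[C@@H]2[C@@H]1OC(=O)c1ccc(O)cc1 | target

## Step count and least certain steps

Total: 17 steps. Longest linear sequence: 15 steps (steps 1–4, 6–14, 16 and 17, from 1); steps 5 and 15 are one-step side branches.

**Step 11 (key step).** The most likely failure is loss of the C6 alkoxide from enolate 20 by E1cB before O-sulfonylation, because the triflimide reacts slowly with a hindered medium-ring enolate; partial reaction through a boat would in addition erode the C6/C7 configuration. Fallback: starting from 18, the rearrangement is run as before, but the enolate is intercepted at −78 °C with Me3SiCl/Et3N, a much faster trap, to give the trimethylsilyl enol ether F1. After isolation, MeLi regenerates the lithium enolate regiospecifically, and N-(5-chloro-2-pyridyl)triflimide converts it into 21, where the route resumes.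

**Step 6 (epoxide opening).** The SN2 attack at C9 may be slow because both neighbours are fully substituted, and BF3 may instead ionise the tertiary C10–O bond, leading to rearrangement or attack at C10. Fallback: starting from 4, a Wittig reaction with Ph3P=CHOMe gives the enol ether F2. Mild acid hydrolyses it and opens the epoxide in a vinylogous sense to the γ-hydroxy enal F3, which is silylated to F4. An alkenyl cuprate made from 11 adds to C9 anti to the C10 silyloxy group in the presence of Me3SiCl and gives the silyl enol ether F5. Rubottom oxidation with dimethyldioxirane brings oxygen to C4 anti to the new alkenyl group and gives the hydroxy aldehyde F6. Seyferth–Gilbert homologation with the Ohira–Bestmann reagent converts F6 into 15, where the route resumes. This path forms the C9–C bond by conjugate addition instead of substitution.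

**Step 14 (epoxidation).** The likely problem is poor facial selectivity and low rate: the Z-substituted allylic alcohol suffers A(1,3) strain in the conformation the titanium–tartrate reagent needs, and the strain-free conformation leads to the threo epoxide.

**Step 10 (enol ether formation).** The alkenyl boronate may be lost by protodeboronation or oxidation before C–O bond formation, and the product is acid-sensitive. Fallback: starting from 16, iododeboronation with I2/NaOH (retention) gives the (E)-iodoalkene F7. An Ullmann-type coupling with 17 (CuI, 3,4,7,8-tetramethyl-1,10-phenanthroline, Cs2CO3, toluene, 80 °C) then gives 18.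

## Further compounds

F1 | step 11 | trimethylsilyl enol ether of the ten-membered ketone (C4 OSiMe3, C6 4-methoxybenzyl ether, C10 OSiEt3) | CC(C)[C@H]1/C=C/[C@](C)(O[Si](CC)(CC)CC)CCC/C(O[Si](C)(C)C)=C\[C@@H]1OCc2ccc(OC)cc2
F2 | step 6 | 2,3-epoxy-1-(methoxymethylene)-3-methylcyclohexane | COC=C1CCC[C@@]2(C)O[C@@H]12
F3 | step 6 | (R)-3-hydroxy-3-methylcyclohex-1-ene-1-carbaldehyde | O=CC1=C[C@](C)(O)CCC1
F4 | step 6 | (R)-3-methyl-3-(triethylsilyloxy)cyclohex-1-ene-1-carbaldehyde | O=CC1=C[C@](C)(O[Si](CC)(CC)CC)CCC1
F5 | step 6 | trimethylsilyl enol ether of the conjugate adduct (C9 alkenyl trans to the C10 silyloxy group) | C[Si](C)(C)OC=C1CCC[C@@](C)(O[Si](CC)(CC)CC)[C@@H]1/C=C/C(C)C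
F6 | step 6 | 1-hydroxy-3-methyl-2-[(E)-3-methylbut-1-enyl]-3-(triethylsilyloxy)cyclohexane-1-carbaldehyde (oxygens cis, alkenyl trans to both) | O=C[C@]1(O)CCC[C@@](C)(O[Si](CC)(CC)CC)[C@@H]1/C=C/C(C)C
F7 | step 10 | (E)-iodoalkene corresponding to 16 | I/C=C/[C@]1(O)CCC[C@@](C)(O[Si](CC)(CC)CC)[C@@H]1/C=C/C(C)C
A1 | alternative 1 | open-chain (Z)-iodoalkene aldehyde, C10 triethylsilyl ether | O=C[C@@H](C(C)C)/C=C/[C@](C)(O[Si](CC)(CC)CC)CCC/C(C)=C\I
A2 | alternative 1 | macrocyclic dienol, C10 triethylsilyl ether (identical with 23) | CC(C)[C@H]1/C=C/[C@](C)(O[Si](CC)(CC)CC)CCC/C(C)=C\[C@@H]1O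
A3 | alternative 2 | open-chain epoxy sulfone, C6 tert-butyldimethylsilyl ether | O=S(=O)(CC/C(C)=C\[C@H](O[Si](C)(C)C(C)(C)C)[C@@H](C(C)C)/C=C/[C@@]1(C)CO1)c1ccccc1
A4 | alternative 2 | macrocyclic C10 alcohol with C2 phenylsulfonyl group (both C2 epimers) | CC(C)[C@H]1/C=C/[C@](C)(O)CC(S(=O)(=O)c2ccccc2)C/C(C)=C\[C@@H]1O[Si](C)(C)C(C)(C)C
A5 | alternative 3 | open-chain (Z)-iodoalkene with terminal alkene, bis-silyl ether | I/C(C)=C\[C@H](O[Si](C)(C)C(C)(C)C)[C@@H](C(C)C)/C=C/[C@](C)(O[Si](CC)(CC)CC)CC=C
A6 | alternative 3 | macrocyclic diene bis-silyl ether | CC(C)[C@H]1/C=C/[C@](C)(O[Si](CC)(CC)CC)CCC/C(C)=C\[C@@H]1O[Si](C)(C)C(C)(C)C
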